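**Plan**

- Units are numbered 1–4 from the catechin end with flavan numbering. The retrosynthesis cuts the interflavan bonds C4(unit 2)–C8(unit 3) and C4(unit 3)–C8(unit 4), then O1–C2 and C3–C4 of unit 1, then C4(unit 1)–C6(unit 2).
- Enabling feature: ring C of unit 1 is the only 2,3-trans heterocycle, and its C2 aryl, C3 oxygen and C4 aryl groups are all mutually trans (all equatorial). O1–C8a–C4a–C4 can therefore come from an o-quinone methide and C2–C3 from an E alkene in an endo [4+2].
- Forward: benzylated epicatechin is oxidised at C4; one part gives the lower dimer (units 3 and 4), the other is halogenated (C8–Br, C6–I) and given a C4 thioether that is inert to Brønsted acid (unit 2).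
- The C6-aryllithium adds to an O-allyl phloroglucinaldehyde and deallylation gives the o-hydroxybenzhydrol. Cycloaddition with an E enol benzoate closes ring C of unit 1, AgBF4 activation of the thioether joins unit 2 to the lower dimer, and ester cleavage and hydrogenolysis finish.
- Stereochemistry: C2 and C3 of units 2–4 come from (−)-epicatechin; the 4β bonds come from attack on the flavan-4-yl cations anti to the C3 oxygen; C2, C3 and C4 of unit 1 come from the E alkene, the endo transition state and the chiral phosphate.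

Key step: step 15

Assumption: the sense of induction of the phosphoric acid in step 15 cannot be predicted with confidence; the route is written for the enantiomer of the acid that screening shows to favour the required face of the quinone methide.

**Step 1**
Reactants: 1 (−)-epicatechin
Product: 2 5,7,3',4'-tetra-O-benzyl-(−)-epicatechin
Conditions: BnBr (4.4 equiv), K2CO3, DMF, 0 °C to rt
Reagents that add atoms: benzyl bromide, BrCc1ccccc1
Why: The four phenols are far more acidic than the secondary 3-hydroxyl, so a K2CO3-mediated Williamson etherification should benzylate only the phenolic oxygens and leave C2 and C3 untouched.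

**Step 2**
Reactants: 2 5,7,3',4'-tetra-O-benzyl-(−)-epicatechin
Product: 3 3,5,7,3',4'-penta-O-benzyl-(−)-epicatechin
Conditions: NaH, BnBr, Bu4NI (cat.), DMF, 0 °C to rt
Reagents that add atoms: benzyl bromide, BrCc1ccccc1
Why: Williamson etherification of the secondary alkoxide caps O3 so that no acidic proton interferes with the later aryllithium step, and no stereocentre is involved.

**Step 3**
Reactants: 3 3,5,7,3',4'-penta-O-benzyl-(−)-epicatechin
Product: 4 4β-(2-ethoxyethoxy)-3,5,7,3',4'-penta-O-benzylepicatechin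
Conditions: DDQ (2 equiv), 2-ethoxyethanol (5 equiv), CH2Cl2, rt
Reagents that add atoms: 2-ethoxyethanol, CCOCCO
Why: In this benzylic oxidation DDQ should abstract the C4 hydride, which is activated by O1 and the 5,7-dialkoxy ring A, and the alcohol should trap the cation anti to the 3-benzyloxy group to give the 4β ether (3,4-trans).

**Step 4**
Reactants: 4 4β-(2-ethoxyethoxy)-3,5,7,3',4'-penta-O-benzylepicatechin; 3 3,5,7,3',4'-penta-O-benzyl-(−)-epicatechin (4 equiv)
Product: 5 deca-O-benzyl procyanidin B2, that is 3,5,7,3',4'-penta-O-benzylepicatechin-(4β→8)-3,5,7,3',4'-penta-O-benzylepicatechin (lower dimer, units 3 and 4)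
Conditions: TMSOTf (0.2 equiv), CH2Cl2, −78 to −40 °C; Et3N quench
Reagents that add atoms: none
Why: Lewis-acid ionisation of the C4 ether gives the flavan-4-yl cation, which the excess nucleophile should attack through C8 in a Friedel–Crafts-type interflavan coupling on the β face, anti to the C3 oxygen and the C2 aryl group, setting the 4β bond of unit 3.

**Step 5**
Reactants: 4 4β-(2-ethoxyethoxy)-3,5,7,3',4'-penta-O-benzylepicatechin
Product: 6 8-bromo-4β-(2-ethoxyethoxy)-3,5,7,3',4'-penta-O-benzylepicatechin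
Conditions: NBS (1.05 equiv), CH2Cl2, −78 to 0 °C, dark
Reagents that add atoms: N-bromosuccinimide, O=C1CCC(=O)N1Br
Why: Electrophilic aromatic bromination of the phloroglucinol-type ring A should go to C8, the more accessible and more reactive of its two free positions, under neutral cold conditions that leave the C4 ether alone.

**Step 6**
Reactants: 6 8-bromo-4β-(2-ethoxyethoxy)-3,5,7,3',4'-penta-O-benzylepicatechin
Product: 7 8-bromo-6-iodo-4β-(2-ethoxyethoxy)-3,5,7,3',4'-penta-O-benzylepicatechin
Conditions: NIS (1.3 equiv), NaHCO3, DMF, 0 °C to rt, dark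
Reagents that add atoms: N-iodosuccinimide, O=C1CCC(=O)N1I
Why: With C8 blocked, electrophilic aromatic iodination can only go to C6 of the still electron-rich ring A (ring B is much less reactive), and the bicarbonate keeps the C4 ether from ionising.

**Step 7**
Reactants: 7 8-bromo-6-iodo-4β-(2-ethoxyethoxy)-3,5,7,3',4'-penta-O-benzylepicatechin
Product: 8 8-bromo-6-iodo-4β-(4-methylphenylthio)-3,5,7,3',4'-penta-O-benzylepicatechin
Conditions: 4-methylbenzenethiol (3 equiv), BF3·OEt2 (0.5 equiv), CH2Cl2, −78 to −20 °C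
Reagents that add atoms: 4-methylbenzenethiol, Cc1ccc(S)cc1
Why: Lewis-acid-mediated SN1 exchange through the C4 cation should deliver the thiol anti to the 3-benzyloxy group (4β), self-condensation being excluded because C6 and C8 are both halogenated, and the thioether should resist Brønsted acid until a thiophile activates it.

**Step 8**
Reactants: 9 2,4,6-trihydroxybenzaldehyde
Product: 10 2,4-bis(benzyloxy)-6-hydroxybenzaldehyde
Conditions: BnBr (2.05 equiv), K2CO3, DMF, 0 °C to rt
Reagents that add atoms: benzyl bromide, BrCc1ccccc1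
Why: Williamson etherification should take the 4-hydroxyl and one ortho hydroxyl, the last ortho hydroxyl being held by a hydrogen bond to the formyl group and reacting much more slowly.

**Step 9**
Reactants: 10 2,4-bis(benzyloxy)-6-hydroxybenzaldehyde
Product: 11 2-allyloxy-4,6-bis(benzyloxy)benzaldehyde
Conditions: allyl bromide, K2CO3, DMF, 50 °C
Reagents that add atoms: allyl bromide, C=CCBr
Why: Williamson allylation of the chelated phenol installs a protecting group that can later be removed without acid, which the benzhydrol of step 10 would not tolerate.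

**Step 10**
Reactants: 8 8-bromo-6-iodo-4β-(4-methylphenylthio)-3,5,7,3',4'-penta-O-benzylepicatechin; 11 2-allyloxy-4,6-bis(benzyloxy)benzaldehyde
Product: 13 [2-allyloxy-4,6-bis(benzyloxy)phenyl][8-bromo-4β-(4-methylphenylthio)-3,5,7,3',4'-penta-O-benzylepicatechin-6-yl]methanol (both carbinol epimers), via C6-aryllithium 12 (not isolated)
Conditions: n-BuLi (1.05 equiv), THF, −78 °C, 10 min; then 11 (1.3 equiv), −78 to −40 °C; aq NH4Cl
Reagents that add atoms: none
Why: Iodine–lithium exchange is much faster than bromine–lithium exchange, so only C6 should be metalated, and 1,2-addition of this aryllithium to the aldehyde should give the tetra-ortho-substituted benzhydrol, whose uncontrolled carbinol centre is erased in step 15.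

**Step 11**
Reactants: 13 the O-allyl benzhydrol
Product: 14 [2-hydroxy-4,6-bis(benzyloxy)phenyl][8-bromo-4β-(4-methylphenylthio)-3,5,7,3',4'-penta-O-benzylepicatechin-6-yl]methanol (both carbinol epimers)
Conditions: Pd(PPh3)4 (5 mol%), morpholine (5 equiv), THF, rt; filtration through Et3N-deactivated silica, used without delay
Reagents that add atoms: none
Why: Tsuji–Trost deallylation with zerovalent palladium and an amine scavenger cleaves the aryl allyl ether under non-acidic conditions, which the acid-labile benzhydrol, the hindered aryl bromide and the thioether should survive.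

**Step 12**
Reactants: 15 3,4-bis(benzyloxy)benzaldehyde
Product: 16 (E)-2-[3,4-bis(benzyloxy)styryl]-4,4,5,5-tetramethyl-1,3,2-dioxaborolane
Conditions: CH2(Bpin)2 (1.2 equiv), LiTMP (lithium 2,2,6,6-tetramethylpiperidide, 1.2 equiv), THF, 0 °C; then 15, −78 °C to rt
Reagents that add atoms: bis(pinacolato)borylmethane, CC1(C)OB(CB2OC(C)(C)C(C)(C)O2)OC1(C)C
Why: The boron-Wittig olefination of an aromatic aldehyde with lithiated bis(pinacolboryl)methane should give the trans alkenylboronate through syn elimination of the boron–oxygen pair.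

**Step 13**
Reactants: 16 (E)-2-[3,4-bis(benzyloxy)styryl]-4,4,5,5-tetramethyl-1,3,2-dioxaborolane
Product: 17 potassium (E)-[3,4-bis(benzyloxy)styryl]trifluoroborate
Conditions: KHF2 (4.5 equiv), MeOH/H2O, rt; recrystallisation
Reagents that add atoms: potassium hydrogen difluoride, F.[F-].[K+]
Why: Fluoride exchange at boron converts the pinacol ester into the crystalline trifluoroborate with retention of the E geometry, and crystallisation should remove any Z isomer.

**Step 14**
Reactants: 17 potassium (E)-[3,4-bis(benzyloxy)styryl]trifluoroborate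
Product: 18 (E)-2-[3,4-bis(benzyloxy)phenyl]vinyl benzoate
Conditions: PhCO2H (1.5 equiv), CuBr (10 mol%), DMAP (20 mol%), 4 Å MS, O2 (1 atm), MeCN, 60 °C
Reagents that add atoms: benzoic acid, OC(=O)c1ccccc1
Why: The CuBr-catalysed oxidative C–O coupling of the Chan–Lam type between an alkenyltrifluoroborate and a carboxylic acid is stereospecific, so the E geometry should be carried into the enol ester.

**Step 15**
Reactants: 14 the o-hydroxybenzhydrol; 18 (E)-2-[3,4-bis(benzyloxy)phenyl]vinyl benzoate (3 equiv)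
Product: 20 3-O-benzoyl-5,7,3',4'-tetra-O-benzylcatechin-(4α→6)-8-bromo-4β-(4-methylphenylthio)-3,5,7,3',4'-penta-O-benzylepicatechin, via o-quinone methide 19 (not isolated)
Conditions: 3,3'-bis(2,4,6-triisopropylphenyl)-1,1'-binaphthyl-2,2'-diyl hydrogen phosphate (10 mol%, enantiomer giving 20), 5 Å MS, PhCF3, −20 °C to rt
Reagents that add atoms: none
Why: Proposed new method: the phosphoric acid should activate the carbinol hydroxyl of 14 while hydrogen-bonding its phenol, so that loss of water (taken up by the sieves) gives the E o-quinone methide 19 held by the chiral phosphate; the enol benzoate then reacts as an electron-rich styrene, its oxygen-bearing carbon bonding to the methide carbon (C3–C4) while the charge developing at the benzylic carbon, stabilised by the 3,4-dibenzyloxyphenyl ring, is captured by the quinone methide oxygen (O1–C2) in an asynchronous inverse-electron-demand hetero-Diels–Alder reaction. The closest known reaction type is the chiral phosphoric acid-catalysed [4+2] cycloaddition of o-quinone methides, generated from o-hydroxybenzhydrols, with styrenes to give 2,4-cis-diarylchromans; the enol ester as 2π partner and the doubly ortho-alkoxylated aryl group on the methide carbon are the untested elements. Ring C of unit 1 closes in a formal [4+2] mode, which in the stepwise limit is a 6-exo-trig capture of the p-alkoxybenzyl cation by the phenolic oxygen. C4 is set by the methide face that the phosphate leaves open (catalyst control, the stereocentres of unit 2 being remote), C3 by the exo position that the benzoate must take on the E alkene once the aryl group sits endo, and C2 by suprafacial addition across the E alkene, which puts aryl and benzoate trans and all three substituents equatorial. The step needs aryl-over-acyloxy regiocontrol, secured by pairing a weakly donating benzoate with a strongly donating dialkoxyphenyl group, and it needs the alkene to outrun arene nucleophiles and the C4–S bond to stay intact, secured by the C8 bromine, the crowding at the methide carbon, the excess of 18 and the inertness of the thioether to Brønsted acid.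

**Step 16**
Reactants: 20 the upper dimer thioether; 5 deca-O-benzyl procyanidin B2 (3 equiv)
Product: 21 benzoate-bearing nonadeca-O-benzyl bromo tetramer
Conditions: AgBF4 (2 equiv), 2,6-di-tert-butyl-4-methylpyridine (2 equiv), 4 Å MS, CH2Cl2/THF, −40 to 0 °C, dark, slow addition of 20
Reagents that add atoms: none
Why: The soft Ag+ ion of AgBF4 should ionise only the C4–S bond (thiophilic activation), and the flavan-4-yl cation of unit 2 should be attacked by C8 of the upper unit of 5 on the β face in a Friedel–Crafts-type coupling, setting the 4β bond of unit 2 while the pyridine buffer protects the interflavan bonds from acid.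

**Step 17**
Reactants: 21 the benzoate-bearing protected tetramer
Product: 22 nonadeca-O-benzyl bromo tetramer (free 3-hydroxyl on unit 1)
Conditions: NaOMe (0.5 equiv), MeOH/THF, 40 °C
Reagents that add atoms: none
Why: Zemplén-type transesterification removes the benzoate, the only group that hydrogenolysis would not cleave, without touching benzyl ethers, the aryl bromide or any stereocentre, since no free phenol is present that could open a ring C.

**Step 18**
Reactants: 22 the nonadeca-O-benzyl bromo tetramer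
Product: 23 CNP0228086.1
Conditions: H2 (1 atm), Pd(OH)2/C, NaOAc (2 equiv), THF/MeOH/H2O, rt
Reagents that add atoms: none
Why: Catalytic hydrogenolysis should cleave all nineteen benzyl ethers and the aryl C–Br bond in one operation, the acetate buffering the HBr so that the acid-sensitive interflavan bonds stay intact.

**Compound list**

1 | (−)-epicatechin | O[C@@H]1Cc2c(O)cc(O)cc2O[C@@H]1c1ccc(O)c(O)c1 | starting material

2 | 5,7,3',4'-tetra-O-benzyl-(−)-epicatechin | c1c(OCc5ccccc5)cc2c(c1OCc5ccccc5)C[C@@H](O)[C@@H](c1ccc(OCc5ccccc5)c(OCc5ccccc5)c1)O2 | intermediate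

3 | 3,5,7,3',4'-penta-O-benzyl-(−)-epicatechin | c1c(OCc5ccccc5)cc2c(c1OCc5ccccc5)C[C@@H](OCc5ccccc5)[C@@H](c1ccc(OCc5ccccc5)c(OCc5ccccc5)c1)O2 | intermediate

4 | 4β-(2-ethoxyethoxy)-3,5,7,3',4'-penta-O-benzylepicatechin | c1c(OCc5ccccc5)cc2c(c1OCc5ccccc5)[C@H](OCCOCC)[C@@H](OCc5ccccc5)[C@@H](c1ccc(OCc5ccccc5)c(OCc5ccccc5)c1)O2 | intermediate

5 | deca-O-benzyl procyanidin B2 (penta-O-benzylepicatechin-(4β→8)-penta-O-benzylepicatechin) | c1c(OCc5ccccc5)cc(OCc5ccccc5)c3c1O[C@H](c1ccc(OCc5ccccc5)c(OCc5ccccc5)c1)[C@H](OCc5ccccc5)[C@H]3c1c(OCc5ccccc5)cc(OCc5ccccc5)c3c1O[C@H](c1ccc(OCc5ccccc5)c(OCc5ccccc5)c1)[C@H](OCc5ccccc5)C3 | intermediate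

6 | 8-bromo-4β-(2-ethoxyethoxy)-3,5,7,3',4'-penta-O-benzylepicatechin | c1c(OCc5ccccc5)c(Br)c2c(c1OCc5ccccc5)[C@H](OCCOCC)[C@@H](OCc5ccccc5)[C@@H](c1ccc(OCc5ccccc5)c(OCc5ccccc5)c1)O2 | intermediate

7 | 8-bromo-6-iodo-4β-(2-ethoxyethoxy)-3,5,7,3',4'-penta-O-benzylepicatechin | Ic1c(OCc5ccccc5)c(Br)c2c(c1OCc5ccccc5)[C@H](OCCOCC)[C@@H](OCc5ccccc5)[C@@H](c1ccc(OCc5ccccc5)c(OCc5ccccc5)c1)O2 | intermediate

8 | 8-bromo-6-iodo-4β-(4-methylphenylthio)-3,5,7,3',4'-penta-O-benzylepicatechin | Ic1c(OCc5ccccc5)c(Br)c2c(c1OCc5ccccc5)[C@H](Sc5ccc(C)cc5)[C@@H](OCc5ccccc5)[C@@H](c1ccc(OCc5ccccc5)c(OCc5ccccc5)c1)O2 | intermediate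

9 | 2,4,6-trihydroxybenzaldehyde | O=Cc1c(O)cc(O)cc1O | starting material

10 | 2,4-bis(benzyloxy)-6-hydroxybenzaldehyde | O=Cc1c(O)cc(OCc5ccccc5)cc1OCc5ccccc5 | intermediate

11 | 2-allyloxy-4,6-bis(benzyloxy)benzaldehyde | O=Cc1c(OCC=C)cc(OCc5ccccc5)cc1OCc5ccccc5 | intermediate

12 | 8-bromo-6-lithio-4β-(4-methylphenylthio)-3,5,7,3',4'-penta-O-benzylepicatechin | [Li]c1c(OCc5ccccc5)c(Br)c2c(c1OCc5ccccc5)[C@H](Sc5ccc(C)cc5)[C@@H](OCc5ccccc5)[C@@H](c1ccc(OCc5ccccc5)c(OCc5ccccc5)c1)O2 | intermediate

13 | [2-allyloxy-4,6-bis(benzyloxy)phenyl][8-bromo-4β-(4-methylphenylthio)-3,5,7,3',4'-penta-O-benzylepicatechin-6-yl]methanol, both carbinol epimers (carbinol centre drawn without configuration) | C=CCOc1cc(OCc5ccccc5)cc(OCc5ccccc5)c1C(O)c1c(OCc5ccccc5)c(Br)c2c(c1OCc5ccccc5)[C@H](Sc5ccc(C)cc5)[C@@H](OCc5ccccc5)[C@@H](c1ccc(OCc5ccccc5)c(OCc5ccccc5)c1)O2 | intermediate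

14 | [2-hydroxy-4,6-bis(benzyloxy)phenyl][8-bromo-4β-(4-methylphenylthio)-3,5,7,3',4'-penta-O-benzylepicatechin-6-yl]methanol, both carbinol epimers (carbinol centre drawn without configuration) | Oc1cc(OCc5ccccc5)cc(OCc5ccccc5)c1C(O)c1c(OCc5ccccc5)c(Br)c2c(c1OCc5ccccc5)[C@H](Sc5ccc(C)cc5)[C@@H](OCc5ccccc5)[C@@H](c1ccc(OCc5ccccc5)c(OCc5ccccc5)c1)O2 | intermediate

15 | 3,4-bis(benzyloxy)benzaldehyde | O=Cc1ccc(OCc5ccccc5)c(OCc5ccccc5)c1 | starting material

16 | (E)-2-[3,4-bis(benzyloxy)styryl]-4,4,5,5-tetramethyl-1,3,2-dioxaborolane | CC1(C)OB(/C=C/c2ccc(OCc5ccccc5)c(OCc5ccccc5)c2)OC1(C)C | intermediate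

17 | potassium (E)-[3,4-bis(benzyloxy)styryl]trifluoroborate | [K+].F[B-](F)(F)/C=C/c1ccc(OCc5ccccc5)c(OCc5ccccc5)c1 | intermediate

18 | (E)-2-[3,4-bis(benzyloxy)phenyl]vinyl benzoate | O=C(O/C=C/c1ccc(OCc5ccccc5)c(OCc5ccccc5)c1)c1ccccc1 | intermediate

19 | (E)-3,5-bis(benzyloxy)-6-{[8-bromo-4β-(4-methylphenylthio)-3,5,7,3',4'-penta-O-benzylepicatechin-6-yl]methylidene}cyclohexa-2,4-dien-1-one (aryl group anti to the carbonyl) | O=C1C=C(OCc5ccccc5)C=C(OCc5ccccc5)/C1=C\c1c(OCc5ccccc5)c(Br)c2c(c1OCc5ccccc5)[C@H](Sc5ccc(C)cc5)[C@@H](OCc5ccccc5)[C@@H](c1ccc(OCc5ccccc5)c(OCc5ccccc5)c1)O2 | intermediate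

20 | 3-O-benzoyl-5,7,3',4'-tetra-O-benzylcatechin-(4α→6)-8-bromo-4β-(4-methylphenylthio)-3,5,7,3',4'-penta-O-benzylepicatechin | c5ccccc5COc1cc(OCc5ccccc5)c2c(c1)O[C@H](c1ccc(OCc5ccccc5)c(OCc5ccccc5)c1)[C@@H](OC(=O)c5ccccc5)[C@@H]2c1c(OCc5ccccc5)c(Br)c2c(c1OCc5ccccc5)[C@H](Sc5ccc(C)cc5)[C@@H](OCc5ccccc5)[C@@H](c1ccc(OCc5ccccc5)c(OCc5ccccc5)c1)O2 | intermediate

21 | nonadeca-O-benzyl tetramer (3-O-benzoyl on unit 1, 8-bromo on unit 2) | c5ccccc5COc1cc(OCc5ccccc5)c2c(c1)O[C@H](c1ccc(OCc5ccccc5)c(OCc5ccccc5)c1)[C@@H](OC(=O)c5ccccc5)[C@@H]2c1c(OCc5ccccc5)c(Br)c2c(c1OCc5ccccc5)[C@H](c1c(OCc5ccccc5)cc(OCc5ccccc5)c3c1O[C@H](c1ccc(OCc5ccccc5)c(OCc5ccccc5)c1)[C@H](OCc5ccccc5)[C@H]3c1c(OCc5ccccc5)cc(OCc5ccccc5)c3c1O[C@H](c1ccc(OCc5ccccc5)c(OCc5ccccc5)c1)[C@H](OCc5ccccc5)C3)[C@@H](OCc5ccccc5)[C@@H](c1ccc(OCc5ccccc5)c(OCc5ccccc5)c1)O2 | intermediate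

22 | nonadeca-O-benzyl tetramer (3-OH of unit 1 free, 8-bromo on unit 2) | c5ccccc5COc1cc(OCc5ccccc5)c2c(c1)O[C@H](c1ccc(OCc5ccccc5)c(OCc5ccccc5)c1)[C@@H](O)[C@@H]2c1c(OCc5ccccc5)c(Br)c2c(c1OCc5ccccc5)[C@H](c1c(OCc5ccccc5)cc(OCc5ccccc5)c3c1O[C@H](c1ccc(OCc5ccccc5)c(OCc5ccccc5)c1)[C@H](OCc5ccccc5)[C@H]3c1c(OCc5ccccc5)cc(OCc5ccccc5)c3c1O[C@H](c1ccc(OCc5ccccc5)c(OCc5ccccc5)c1)[C@H](OCc5ccccc5)C3)[C@@H](OCc5ccccc5)[C@@H](c1ccc(OCc5ccccc5)c(OCc5ccccc5)c1)O2 | intermediate

23 | CNP0228086.1 | Oc1cc(O)c2c(c1)O[C@H](c1ccc(O)c(O)c1)[C@@H](O)[C@@H]2c1c(O)cc2c(c1O)[C@H](c1c(O)cc(O)c3c1O[C@H](c1ccc(O)c(O)c1)[C@H](O)[C@H]3c1c(O)cc(O)c3c1O[C@H](c1ccc(O)c(O)c1)[C@H](O)C3)[C@@H](O)[C@@H](c1ccc(O)c(O)c1)O2 | target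

**Step count and risks**

Total step count: 18. Longest linear sequence: 12 steps from (−)-epicatechin (steps 1, 2, 3, 5, 6, 7, 10, 11, 15, 16, 17, 18).

Steps most likely to fail:

1. Step 15 (Proposed new method). The quinone methide may be intercepted by arene positions instead of the alkene (Friedel–Crafts oligomerisation), the alkene may add with the wrong regiochemistry or on the wrong face, or closure may give the 2,4-trans chroman. The fallback sets out from 6 and comes back at 20, using the classical cationic interflavan coupling with orthogonal leaving groups. Compound 6 would be treated with 4-methylbenzenethiol and BF3·OEt2 to give 8-bromo-4β-(4-methylphenylthio)-3,5,7,3',4'-penta-O-benzylepicatechin F1, whose only free ring A position is C6. Commercial (+)-catechin would be benzylated (BnBr, K2CO3) to 5,7,3',4'-tetra-O-benzyl-(+)-catechin F2, benzoylated (BzCl, pyridine, DMAP) to 3-O-benzoyl-5,7,3',4'-tetra-O-benzylcatechin F3 and oxidised (DDQ, 2-ethoxyethanol) to 3-O-benzoyl-4-(2-ethoxyethoxy)-5,7,3',4'-tetra-O-benzylcatechin F4 (drawn 4β; this centre is lost on ionisation). TMSOTf at −78 °C would ionise only the C4 ether of F4, and C6 of F1 (in excess, F4 added slowly) should attack the catechin cation anti to the 3-benzoate (4α) to give 20, the thioether being inert to the hard Lewis acid.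

2. Step 16. The cation of unit 2 may be captured at the wrong arene position of 5 (C6 sites) or by ring A of unit 1 of a second molecule of 20 (self-condensation), or the hindered thioether may ionise sluggishly. The fallback sets out from 20 and comes back at 21, replacing the dimer-plus-dimer coupling by a stepwise chain extension. Under the same buffered AgBF4 conditions 20 would be coupled with an excess of monomer 4, which reacts through its C8 while its own C4 ether survives the buffered soft activation, to give 3-O-benzoyl-tetra-O-benzylcatechin-(4α→6)-8-bromo-penta-O-benzylepicatechin-(4β→8)-4β-(2-ethoxyethoxy)-penta-O-benzylepicatechin F5. TMSOTf at −78 °C with an excess of 3 would then ionise the C4 ether of unit 3 and attach unit 4 through its C8 on the β face, giving 21.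

3. Step 10. Addition of the doubly ortho-substituted aryllithium to the doubly ortho-substituted aldehyde may be too slow, so that proton transfer or halogen scrambling takes over. The fallback sets out from 8 and comes back at 14 (step 11 is then not needed), reversing the roles of the two partners. Aryllithium 12, made as before, would be quenched with DMF to give 8-bromo-6-formyl-4β-(4-methylphenylthio)-3,5,7,3',4'-penta-O-benzylepicatechin F6. Commercial 3,5-bis(benzyloxy)phenol would be converted with EtMgBr into bromomagnesium 3,5-bis(benzyloxy)phenolate F7. In toluene/CH2Cl2 this bromomagnesium phenolate should add to F6 through its ortho carbon in a chelation-controlled ortho-hydroxyalkylation of the phenol, giving the free o-hydroxybenzhydrol 14 directly after an aqueous NH4Cl work-up.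

**Further compounds**

F1 | step 15 | 8-bromo-4β-(4-methylphenylthio)-3,5,7,3',4'-penta-O-benzylepicatechin | c1c(OCc5ccccc5)c(Br)c2c(c1OCc5ccccc5)[C@H](Sc5ccc(C)cc5)[C@@H](OCc5ccccc5)[C@@H](c1ccc(OCc5ccccc5)c(OCc5ccccc5)c1)O2

F2 | step 15 | 5,7,3',4'-tetra-O-benzyl-(+)-catechin | c5ccccc5COc1cc(OCc5ccccc5)c2c(c1)O[C@H](c1ccc(OCc5ccccc5)c(OCc5ccccc5)c1)[C@@H](O)C2

F3 | step 15 | 3-O-benzoyl-5,7,3',4'-tetra-O-benzylcatechin | c5ccccc5COc1cc(OCc5ccccc5)c2c(c1)O[C@H](c1ccc(OCc5ccccc5)c(OCc5ccccc5)c1)[C@@H](OC(=O)c5ccccc5)C2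

F4 | step 15 | 3-O-benzoyl-4β-(2-ethoxyethoxy)-5,7,3',4'-tetra-O-benzylcatechin | c5ccccc5COc1cc(OCc5ccccc5)c2c(c1)O[C@H](c1ccc(OCc5ccccc5)c(OCc5ccccc5)c1)[C@@H](OC(=O)c5ccccc5)[C@H]2OCCOCC

F5 | step 16 | 3-O-benzoyl-tetra-O-benzylcatechin-(4α→6)-8-bromo-penta-O-benzylepicatechin-(4β→8)-4β-(2-ethoxyethoxy)-penta-O-benzylepicatechin | c5ccccc5COc1cc(OCc5ccccc5)c2c(c1)O[C@H](c1ccc(OCc5ccccc5)c(OCc5ccccc5)c1)[C@@H](OC(=O)c5ccccc5)[C@@H]2c1c(OCc5ccccc5)c(Br)c2c(c1OCc5ccccc5)[C@H](c1c(OCc5ccccc5)cc(OCc5ccccc5)c3c1O[C@H](c1ccc(OCc5ccccc5)c(OCc5ccccc5)c1)[C@H](OCc5ccccc5)[C@H]3OCCOCC)[C@@H](OCc5ccccc5)[C@@H](c1ccc(OCc5ccccc5)c(OCc5ccccc5)c1)O2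

F6 | step 10 | 8-bromo-6-formyl-4β-(4-methylphenylthio)-3,5,7,3',4'-penta-O-benzylepicatechin | O=Cc1c(OCc5ccccc5)c(Br)c2c(c1OCc5ccccc5)[C@H](Sc5ccc(C)cc5)[C@@H](OCc5ccccc5)[C@@H](c1ccc(OCc5ccccc5)c(OCc5ccccc5)c1)O2

F7 | step 10 | bromomagnesium 3,5-bis(benzyloxy)phenolate | Br[Mg]Oc1cc(OCc5ccccc5)cc(OCc5ccccc5)c1
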